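The oxolane ring (O1, C2 bearing the aryl group, C3 bearing CH2OAc, C4 the tertiary carbinol, C5) is cut at C4–C5 and C5–O1. C5 is an isolated ring CH2 flanked by O1 and C4, so it can enter as carbon monoxide. A phosphinite docked on the C2 hydroxyl of an acyclic (1S,2R,E)-1,4-diaryl-2-(silyloxymethyl)but-3-en-1-ol steers rhodium hydroformylation to C4; the γ-hydroxy aldehyde closes to the lactol, so one operation forms both bonds and the ring. An Evans syn-aldol supplies the precursor; lactol dehydration and enol ether hydroboration then set the C4 hydroxyl anti to the C3 side chain.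

Key step: step 6

Remark (numbering and abbreviations): ring numbering O1, C2 (aryl-bearing), C3 (CH2O-bearing), C4 (future tertiary carbinol), C5 (carbon from CO) is used for all compounds, open-chain ones included; Ar = 4-(benzyloxy)-3-methoxyphenyl; TIPS = tri(propan-2-yl)silyl.

Remark (precursor design): precursor 12 carries a single free hydroxyl, at C2. The primary oxygen is itself homoallylic and would give the wrong lactol if it bound phosphorus, so it is capped as a bulky TIPS ether; TIPS should also resist O-to-O migration and shield one face of C4 in step 8. The phenols are benzyl ethers, which keep the styrene electron-rich and should weaken the benzylic rhodium alternative.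

Remark (lactol isomers): 16 and 17 are drawn as the C3/C4-trans isomer expected to predominate; the C4 epimer and both anomers converge to 18 in step 7.

Step 1
Reactants: 1 4-(benzyloxy)-3-methoxybenzaldehyde; 2 (2-carboxyethyl)triphenylphosphonium bromide
Product: 4 (E)-4-[4-(benzyloxy)-3-methoxyphenyl]but-3-enoic acid, via ylide carboxylate 3 (not isolated)
Conditions: NaN(SiMe3)2 (2.1 equiv), THF, 0 °C → rt; then aq. HCl; crystallisation
Reagents that add atoms: none
Why: Wittig olefination; a ylide carrying a carboxylate two atoms from phosphorus is known to give the E-styrene with aromatic aldehydes, the double bond stays in the β,γ-position because it is conjugated with the arene, and crystallisation of the acid should remove residual Z isomer.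

Step 2
Reactants: 4 (E)-4-Ar-but-3-enoic acid; 5 (S)-4-benzyl-2-oxazolidinone
Product: 7 (S)-4-benzyl-3-[(E)-4-Ar-but-3-enoyl]oxazolidin-2-one, via mixed pivalic anhydride 6 (not isolated)
Conditions: t-BuCOCl, Et3N, THF, −20 °C; then LiCl, 5, −20 °C → rt
Reagents that add atoms: none
Why: N-acylation of the oxazolidinone through a mixed anhydride; the lithium-activated oxazolidinone attacks the less hindered acyl group under conditions mild enough to leave the β,γ-alkene in place.

Step 3
Reactants: 7 (S)-4-benzyl-3-[(E)-4-Ar-but-3-enoyl]oxazolidin-2-one; 1 4-(benzyloxy)-3-methoxybenzaldehyde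
Product: 10 (S)-4-benzyl-3-{(2S,3E)-4-Ar-2-[(S)-Ar(hydroxy)methyl]but-3-enoyl}oxazolidin-2-one, via dibutylboron Z-dienolate 8 (not isolated), via dibutylboron aldolate 9 (not isolated)
Conditions: Bu2BOTf, iPr2NEt, CH2Cl2, −78 → 0 °C; then 1, −78 → 0 °C; then pH 7 buffer, MeOH, H2O2, 0 °C
Reagents that add atoms: none
Why: Evans syn-aldol reaction; soft enolisation gives the Z boron dienolate, which reacts at its α-carbon through a chair (Zimmerman–Traxler) transition state with the auxiliary carbonyl turned away from the enolate oxygen, so the aldehyde adds to the face opposite the benzyl group and sets C3 and C2 together as the (2S,3S) syn adduct.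

Step 4
Reactants: 10 syn-aldol imide
Product: 11 (1S,2R)-1-Ar-2-[(E)-2-Ar-ethenyl]propane-1,3-diol
Conditions: LiBH4, MeOH (1 equiv), THF, 0 °C
Reagents that add atoms: none
Why: Reductive cleavage of an N-acyloxazolidinone; hydride attacks the lithium-activated exocyclic carbonyl and releases the 1,3-diol and the auxiliary without touching the styrene or either stereocentre.

Step 5
Reactants: 11 (1S,2R)-1-Ar-2-[(E)-2-Ar-ethenyl]propane-1,3-diol
Product: 12 (1S,2R,3E)-1,4-bis(Ar)-2-[(TIPS-oxy)methyl]but-3-en-1-ol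
Conditions: TIPSCl, imidazole, CH2Cl2, 0 °C → rt
Reagents that add atoms: chlorotri(propan-2-yl)silane, CC(C)[Si](Cl)(C(C)C)C(C)C
Why: Selective silylation; the bulky silyl chloride reacts only with the primary hydroxyl and leaves the hindered benzylic C2 hydroxyl free as the sole docking site for step 6.

Step 6
Reactants: 12 (1S,2R,3E)-1,4-bis(Ar)-2-[(TIPS-oxy)methyl]but-3-en-1-ol; 13 carbon monoxide
Product: 16 (3S,4R,5S)-5-Ar-3-(Ar-methyl)-4-[(TIPS-oxy)methyl]oxolan-2-ol (anomer mixture), via substrate diphenylphosphinite 14 (not isolated), via γ-hydroxy aldehyde 15 (not isolated)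
Conditions: Rh(acac)(CO)2 (cat.), Ph2POMe (cat.), CO/H2 (1:1, 40 bar), 4 Å MS, THF, 60 °C
Reagents that add atoms: none
Why: Ph2POMe exchanges its methoxy group for the C2 oxygen to give phosphinite 14, the rhodium hydride held on that phosphorus adds across the alkene through a six-membered chelate (Rh–P–O–C2–C3–C4) so that rhodium ends on C4 and hydrogen on the benzylic carbon, CO insertion and hydrogenolysis of the acyl give the C4 formyl group, and phosphinite exchange frees γ-hydroxy aldehyde 15 and returns the ligand. The closest known reaction type is the branched-selective hydroformylation of homoallylic alcohols to γ-lactols with a catalytic, reversibly bound phosphinite directing group, which extends to 1,2-disubstituted alkenes. The ring closes by hemiacetal formation, O1 adding to the formyl carbon C5 in a 5-exo-trig mode. The new C4 and C5 centres need no control (C3/C4-trans expected, C5 as anomers) because both are deleted in step 7, while C2 and C3 are not touched. The selectivity needed is regiochemical, formyl at C4 and not at the benzylic carbon; it rests on the single free hydroxyl at C2, on the preference for the six- over the seven-membered chelate, and on the electron-rich arene, which should disfavour benzylic rhodium. CO-rich pressure and moderate temperature should hold back hydrogenation and isomerisation of the styrene, and molecular sieves protect the P–O exchange from hydrolysis.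

Step 7
Reactants: 16 lactol
Product: 18 (2S,3R)-2-Ar-4-(Ar-methyl)-3-[(TIPS-oxy)methyl]-2,3-dihydrofuran, via anomeric methanesulfonate 17 (not isolated)
Conditions: MsCl, Et3N (excess), THF, −40 → 60 °C; filtration through Et3N-deactivated silica, used directly
Reagents that add atoms: none
Why: Hemiacetal dehydration by sulfonylation–elimination; the anomeric mesylate ionises to the oxocarbenium ion, whose only β-hydrogen (on C4) is removed by Et3N, giving the C4=C5 enol ether and erasing the C4 and C5 centres while C2 and C3 stay fixed.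

Step 8
Reactants: 18 2,3-dihydrofuran
Product: 20 (3S,4R,5S)-5-Ar-3-(Ar-methyl)-4-[(TIPS-oxy)methyl]oxolan-3-ol, via C4 alkylborane 19 (not isolated)
Conditions: BH3·THF, THF, 0 °C → rt; then aq. NaOH, H2O2, 0 °C → rt
Reagents that add atoms: hydrogen peroxide, OO
Why: Hydroboration–oxidation of an enol ether; polarisation by O1 puts boron on C4 and hydrogen on C5, syn addition takes the face opposite the adjacent C3 CH2OTIPS group, and oxidation with retention gives the C4 hydroxyl anti to the C3 side chain (route C4 = S).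

Step 9
Reactants: 20 silyl ether
Product: 21 (3S,4R,5S)-5-Ar-3-(Ar-methyl)-4-(hydroxymethyl)oxolan-3-ol
Conditions: Bu4NF, THF, 0 °C → rt
Reagents that add atoms: none
Why: Fluoride-mediated desilylation driven by Si–F bond formation; benzyl ethers, the ring and the tertiary alcohol are inert.

Step 10
Reactants: 21 diol
Product: 22 [(2S,3R,4S)-2-Ar-4-(Ar-methyl)-4-hydroxyoxolan-3-yl]methyl acetate
Conditions: Ac2O, pyridine, CH2Cl2, 0 °C → rt
Reagents that add atoms: acetic anhydride, CC(=O)OC(C)=O
Why: Selective O-acylation; the primary hydroxyl is acetylated, the tertiary C4 hydroxyl is too hindered to react without a nucleophilic catalyst, and the phenols are still benzylated.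

Step 11
Reactants: 22 dibenzyl ether acetate
Product: 23 olivil monoacetate, [(2S,3R,4S)-4-hydroxy-2-(4-hydroxy-3-methoxyphenyl)-4-(4-hydroxy-3-methoxybenzyl)oxolan-3-yl]methyl acetate
Conditions: H2 (1 atm), Pd/C, EtOAc, rt, stopped at uptake of two equivalents
Reagents that add atoms: none
Why: Catalytic hydrogenolysis; the two aryl benzyl ethers should cleave much faster than the dialkyl-type benzylic C2–O1 bond in a neutral aprotic solvent, and the acetate and all three stereocentres are untouched.

Compound list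
1 | 4-(benzyloxy)-3-methoxybenzaldehyde | COc1cc(C=O)ccc1OCc1ccccc1 | starting material
2 | (2-carboxyethyl)triphenylphosphonium bromide | OC(=O)CC[P+](c1ccccc1)(c1ccccc1)c1ccccc1.[Br-] | starting material
3 | sodium 3-(triphenylphosphoranylidene)propanoate, ylide carboxylate (not isolated) | [Na+].[O-]C(=O)CC=P(c1ccccc1)(c1ccccc1)c1ccccc1 | intermediate
4 | (E)-4-[4-(benzyloxy)-3-methoxyphenyl]but-3-enoic acid | COc1cc(/C=C/CC(=O)O)ccc1OCc1ccccc1 | intermediate
5 | (S)-4-benzyl-2-oxazolidinone | O=C1N[C@@H](Cc2ccccc2)CO1 | starting material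
6 | mixed anhydride of 4 with pivalic acid (not isolated) | COc1cc(/C=C/CC(=O)OC(=O)C(C)(C)C)ccc1OCc1ccccc1 | intermediate
7 | (S)-4-benzyl-3-[(E)-4-Ar-but-3-enoyl]oxazolidin-2-one | COc1cc(/C=C/CC(=O)N2[C@@H](Cc3ccccc3)COC2=O)ccc1OCc1ccccc1 | intermediate
8 | dibutylboron Z-dienolate of 7 (not isolated) | CCCCB(CCCC)O/C(=C\C=C\c1ccc(OCc2ccccc2)c(OC)c1)N1[C@@H](Cc2ccccc2)COC1=O | intermediate
9 | O-dibutylboryl aldolate of 10 (not isolated) | COc1cc(/C=C/[C@H](C(=O)N2[C@@H](Cc3ccccc3)COC2=O)[C@H](OB(CCCC)CCCC)c2ccc(OCc3ccccc3)c(OC)c2)ccc1OCc1ccccc1 | intermediate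
10 | (S)-4-benzyl-3-{(2S,3E)-4-Ar-2-[(S)-Ar(hydroxy)methyl]but-3-enoyl}oxazolidin-2-one | COc1cc(/C=C/[C@H](C(=O)N2[C@@H](Cc3ccccc3)COC2=O)[C@H](O)c2ccc(OCc3ccccc3)c(OC)c2)ccc1OCc1ccccc1 | intermediate
11 | (1S,2R)-1-Ar-2-[(E)-2-Ar-ethenyl]propane-1,3-diol | COc1cc(/C=C/[C@H](CO)[C@H](O)c2ccc(OCc3ccccc3)c(OC)c2)ccc1OCc1ccccc1 | intermediate
12 | (1S,2R,3E)-1,4-bis(Ar)-2-[(TIPS-oxy)methyl]but-3-en-1-ol | COc1cc(/C=C/[C@H](CO[Si](C(C)C)(C(C)C)C(C)C)[C@H](O)c2ccc(OCc3ccccc3)c(OC)c2)ccc1OCc1ccccc1 | intermediate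
13 | carbon monoxide | [C-]#[O+] | starting material
14 | O-diphenylphosphinite of 12 at the C2 oxygen (not isolated) | COc1cc(/C=C/[C@H](CO[Si](C(C)C)(C(C)C)C(C)C)[C@H](OP(c2ccccc2)c2ccccc2)c2ccc(OCc3ccccc3)c(OC)c2)ccc1OCc1ccccc1 | intermediate
15 | (3R,4S)-4-Ar-2-(Ar-methyl)-4-hydroxy-3-[(TIPS-oxy)methyl]butanal, C2 epimers (not isolated) | COc1cc(CC(C=O)[C@H](CO[Si](C(C)C)(C(C)C)C(C)C)[C@H](O)c2ccc(OCc3ccccc3)c(OC)c2)ccc1OCc1ccccc1 | intermediate
16 | (3S,4R,5S)-5-Ar-3-(Ar-methyl)-4-[(TIPS-oxy)methyl]oxolan-2-ol, anomer mixture | COc1cc(C[C@@H]2C(O)O[C@H](c3ccc(OCc4ccccc4)c(OC)c3)[C@H]2CO[Si](C(C)C)(C(C)C)C(C)C)ccc1OCc1ccccc1 | intermediate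
17 | anomeric methanesulfonate of 16 (not isolated) | COc1cc(C[C@@H]2C(OS(C)(=O)=O)O[C@H](c3ccc(OCc4ccccc4)c(OC)c3)[C@H]2CO[Si](C(C)C)(C(C)C)C(C)C)ccc1OCc1ccccc1 | intermediate
18 | (2S,3R)-2-Ar-4-(Ar-methyl)-3-[(TIPS-oxy)methyl]-2,3-dihydrofuran | COc1cc(CC2=CO[C@H](c3ccc(OCc4ccccc4)c(OC)c3)[C@H]2CO[Si](C(C)C)(C(C)C)C(C)C)ccc1OCc1ccccc1 | intermediate
19 | C4 alkylborane (BH2 on C4, anti to the C3 side chain) from 18 (not isolated) | COc1cc(C[C@@]2(B)CO[C@H](c3ccc(OCc4ccccc4)c(OC)c3)[C@H]2CO[Si](C(C)C)(C(C)C)C(C)C)ccc1OCc1ccccc1 | intermediate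
20 | (3S,4R,5S)-5-Ar-3-(Ar-methyl)-4-[(TIPS-oxy)methyl]oxolan-3-ol | COc1cc(C[C@@]2(O)CO[C@H](c3ccc(OCc4ccccc4)c(OC)c3)[C@H]2CO[Si](C(C)C)(C(C)C)C(C)C)ccc1OCc1ccccc1 | intermediate
21 | (3S,4R,5S)-5-Ar-3-(Ar-methyl)-4-(hydroxymethyl)oxolan-3-ol | COc1cc(C[C@@]2(O)CO[C@H](c3ccc(OCc4ccccc4)c(OC)c3)[C@H]2CO)ccc1OCc1ccccc1 | intermediate
22 | [(2S,3R,4S)-2-Ar-4-(Ar-methyl)-4-hydroxyoxolan-3-yl]methyl acetate | COc1cc(C[C@@]2(O)CO[C@H](c3ccc(OCc4ccccc4)c(OC)c3)[C@H]2COC(C)=O)ccc1OCc1ccccc1 | intermediate
23 | olivil monoacetate, [(2S,3R,4S)-4-hydroxy-2-(4-hydroxy-3-methoxyphenyl)-4-(4-hydroxy-3-methoxybenzyl)oxolan-3-yl]methyl acetate | COc1cc(C[C@@]2(O)CO[C@H](c3ccc(O)c(OC)c3)[C@H]2COC(C)=O)ccc1O | target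

Total step count: 11
Longest linear sequence: 11 steps (1 and 2 to 23)

Steps most likely to fail

1. Step 6. Hydrometalation may follow the electronic bias of the styrene and put rhodium on the benzylic carbon, which gives a formyl group that cannot close the ring. Phosphinite exchange at the hindered C2 hydroxyl may also be slow enough for undirected catalysis or alkene hydrogenation to take over. The fallback sets out from 12 and returns at 16, replacing CO insertion by a silicon-tethered radical cyclisation. The C2 hydroxyl of 12 would be silylated with (bromomethyl)chlorodimethylsilane (Et3N, CH2Cl2) to the (bromomethyl)dimethylsilyl ether F1. Bu3SnH/AIBN (benzene, 80 °C, slow addition) should then give 6-exo-trig attack of the silylmethyl radical on C4, with the benzylic radical quenched by the stannane, to form the 1,2-oxasilinane F2. Tamao oxidation (H2O2, KF, KHCO3, THF/MeOH) would give the 1,4-diol F3 in which C5 is a CH2OH group. TEMPO/PhI(OAc)2 (CH2Cl2, rt) should oxidise the primary alcohol through the lactol to the lactone F4, and DIBAL-H (CH2Cl2, −78 °C) returns lactol 16.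

2. Step 8. Boron may add slowly to the fully substituted C4 or from the wrong face, or the β-alkoxyborane may fragment with ring opening before oxidation. The fallback sets out from 18 and returns at 20, delivering oxygen first and hydride second. Epoxidation with dimethyldioxirane (acetone/CH2Cl2, −78 → 0 °C) anti to the C3 side chain would give the 4,5-epoxide F5. LiBHEt3 (THF, −78 → 0 °C) should open this anomeric epoxide by hydride attack at the acetal carbon C5, giving 20 with the oxygen already on C4.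

3. Step 7. The anomeric sulfonate may ionise without clean loss of the C4 proton (return to lactol, anomeric chloride, anhydro dimer), and the acid-labile enol ether may hydrate or oligomerise on isolation. The fallback sets out from 16 and returns at 18, using a thermal syn-elimination under neutral conditions. PhSSPh/Bu3P (pyridine, rt) would convert the lactol into the phenyl thioacetal F6. One equivalent of mCPBA (CH2Cl2, −78 °C) gives the sulfoxide F7, and heating (toluene, Et3N, 90 °C) should expel benzenesulfenic acid with the C4 hydrogen to give 18.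

Further compounds
F1 | step 6 | C2-O-(bromomethyl)dimethylsilyl ether of 12 | COc1cc(/C=C/[C@H](CO[Si](C(C)C)(C(C)C)C(C)C)[C@H](O[Si](C)(C)CBr)c2ccc(OCc3ccccc3)c(OC)c2)ccc1OCc1ccccc1
F2 | step 6 | (5R,6S)-6-Ar-4-(Ar-methyl)-2,2-dimethyl-5-[(TIPS-oxy)methyl]-1,2-oxasilinane, C4 epimers | COc1cc(CC2C[Si](C)(C)O[C@H](c3ccc(OCc4ccccc4)c(OC)c3)[C@H]2CO[Si](C(C)C)(C(C)C)C(C)C)ccc1OCc1ccccc1
F3 | step 6 | (3R,4S)-4-Ar-2-(Ar-methyl)-3-[(TIPS-oxy)methyl]butane-1,4-diol, C2 epimers | COc1cc(CC(CO)[C@H](CO[Si](C(C)C)(C(C)C)C(C)C)[C@H](O)c2ccc(OCc3ccccc3)c(OC)c2)ccc1OCc1ccccc1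
F4 | step 6 | (4R,5S)-5-Ar-3-(Ar-methyl)-4-[(TIPS-oxy)methyl]oxolan-2-one, C3 epimers | COc1cc(CC2C(=O)O[C@H](c3ccc(OCc4ccccc4)c(OC)c3)[C@H]2CO[Si](C(C)C)(C(C)C)C(C)C)ccc1OCc1ccccc1
F5 | step 8 | 4,5-epoxide of 18 (2,6-dioxabicyclo[3.1.0]hexane, oxirane oxygen anti to the C3 side chain) | COc1cc(C[C@@]2(O3)[C@H]3O[C@H](c3ccc(OCc4ccccc4)c(OC)c3)[C@H]2CO[Si](C(C)C)(C(C)C)C(C)C)ccc1OCc1ccccc1
F6 | step 7 | phenyl thioacetal of 16 (SPh in place of the lactol OH) | COc1cc(C[C@@H]2C(Sc3ccccc3)O[C@H](c3ccc(OCc4ccccc4)c(OC)c3)[C@H]2CO[Si](C(C)C)(C(C)C)C(C)C)ccc1OCc1ccccc1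
F7 | step 7 | S-oxide of F6 (anomeric phenyl sulfoxide) | COc1cc(C[C@@H]2C(S(=O)c3ccccc3)O[C@H](c3ccc(OCc4ccccc4)c(OC)c3)[C@H]2CO[Si](C(C)C)(C(C)C)C(C)C)ccc1OCc1ccccc1
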